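**Strategy.** The route rests on cutting both phenolic C–O bonds of the resorcinol ring back to aryl C–H bonds, so the whole C15 chain can be built on a plain phenyl group. In the benzene ring (chain carbon = C1) the two OH groups sit on C3 and C5, meta to the chain and to each other. These are the only C–H sites without an ortho neighbour, so one pot of twofold iridium-catalysed borylation and N-oxide oxidation should install both oxygens without protecting groups. The precursor is the complete (8Z,10R)-1-phenylpentadec-8-en-10-yl acetate, with stereocentre, Z-alkene and acetate already in place, made in three steps from (R)-oct-1-yn-3-ol.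

Key step: step 4

Remark on numbering and configuration: the chain is numbered from the aryl-bearing CH2 (C1), so the alkene is C8=C9 and the oxygenated stereocentre is C10; the descriptor stays R from 1 to 11 because the unsaturated C9 substituent outranks pentyl at every stage and no step breaks a bond at C10.

**Step 1**
Reactants: 1 (R)-oct-1-yn-3-ol; 2 (7-bromoheptyl)benzene
Product: 4 (10R)-1-phenylpentadec-8-yn-10-ol, via dilithium alkynide-alkoxide 3 (not isolated)
Conditions: 1 (1.2 equiv), n-BuLi (2.4 equiv), THF, −78 → −20 °C; then DMPU, Bu4NI (cat.), 2 (1.0 equiv), −20 °C → rt; aq. NH4Cl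
Reagents that add atoms: none
Why: Acetylide SN2 alkylation of a propargylic alkoxide–alkynide dianion, in which the sp carbanion is far more nucleophilic than the hindered secondary lithium alkoxide, so the primary bromide (activated by DMPU and catalytic iodide) should be displaced at carbon while the C10 stereocentre is carried over unchanged from 1.

**Step 2**
Reactants: 4 (10R)-1-phenylpentadec-8-yn-10-ol
Product: 5 (8Z,10R)-1-phenylpentadec-8-en-10-ol
Conditions: H2 (1 atm), Lindlar catalyst (Pd/CaCO3, Pb-poisoned), quinoline, EtOAc, rt, stopped after one equivalent of H2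
Reagents that add atoms: none
Why: Lindlar semi-hydrogenation, in which syn delivery of one equivalent of H2 on poisoned palladium should give the Z-alkene and stop there, leaving the benzene ring, the allylic C–O bond and the C10 configuration untouched.

**Step 3**
Reactants: 5 (8Z,10R)-1-phenylpentadec-8-en-10-ol
Product: 6 (8Z,10R)-1-phenylpentadec-8-en-10-yl acetate
Conditions: Ac2O, pyridine, DMAP (cat.), CH2Cl2, 0 °C → rt
Reagents that add atoms: acetic anhydride, CC(=O)OC(C)=O
Why: DMAP-catalysed O-acylation of the secondary allylic alcohol (nucleophilic catalysis via N-acetylpyridinium), which takes place at oxygen without breaking the C10–O bond, so configuration and Z-geometry are retained.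

**Step 4**
Reactants: 6 (8Z,10R)-1-phenylpentadec-8-en-10-yl acetate; 7 bis(pinacolato)diboron
Product: 11 (8Z,10R)-1-(3,5-dihydroxyphenyl)pentadec-8-en-10-yl acetate, via meta-monoboronate 8 (not isolated), via 3,5-bis(boronate) 9 (not isolated), via bis(aryl borate) 10 (not isolated)
Conditions: [Ir(OMe)(cod)]2 (3 mol%), dtbpy (6 mol%), 7 (2.5 equiv), THF, 60 °C; evaporate volatiles; then Me3NO (anhydrous, 6 equiv), THF, 50 °C; aq. NH4Cl; SiO2 chromatography
Reagents that add atoms: trimethylamine N-oxide, C[N+](C)(C)[O-] (both phenolic oxygens); bis(pinacolato)diboron 7, CC1(C)OB(OC1(C)C)B1OC(C)(C)C(C)(C)O1 (Bpin groups of intermediates 8–10 only, none of its atoms remain in 11)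
Why: Proposed new method: [Ir(OMe)(cod)]2, dtbpy and B2pin2 form the 16-electron (dtbpy)Ir(Bpin)3, which cleaves an aromatic C–H bond by boryl-assisted oxidative addition, reductively eliminates Ar–Bpin and is regenerated by B2pin2; added Me3NO then binds each boron, the aryl group shifts from B to O with loss of NMe3, and work-up hydrolyses the aryl borates to the phenols. The closest known reaction type is the one-pot Ir-catalysed C–H borylation/oxidation that converts 1,3-disubstituted arenes into 3,5-disubstituted phenols, together with N-oxide hydroxylation of aryl pinacol boronates; what has not been shown is the twofold version on a monoalkylbenzene that carries an internal Z-alkene and an allylic acetate. No ring is closed and no stereocentre is formed; C10 and the C8=C9 geometry are spectators. The regioselectivity needed (C3 and C5 only) is secured sterically: the crowded tris(boryl) catalyst avoids C–H bonds ortho to the chain or to a Bpin group, so monoboronate 8 can react further only at C5, whereas the competing para-monoboronate has no free site left and should end as a less polar monophenol that chromatography removes. The chemoselectivity needed (aryl C–H over alkene and acetate) rests on the faster reaction of unhindered arene C–H bonds than of a 1,2-disubstituted alkene flanked by a branched carbon, on the mild temperature, and on an oxidant that neither epoxidises alkenes nor cleaves esters.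

**Compound list**
1 | (R)-oct-1-yn-3-ol | CCCCC[C@H](C#C)O | starting material
2 | (7-bromoheptyl)benzene | BrCCCCCCCc1ccccc1 | starting material
3 | dilithium salt of 1 (C1 acetylide and C3 alkoxide, R) | CCCCC[C@H](C#[C-])[O-].[Li+].[Li+] | intermediate (not isolated)
4 | (10R)-1-phenylpentadec-8-yn-10-ol | CCCCC[C@H](C#CCCCCCCCc1ccccc1)O | intermediate
5 | (8Z,10R)-1-phenylpentadec-8-en-10-ol | CCCCC[C@H](/C=C\CCCCCCCc1ccccc1)O | intermediate
6 | (8Z,10R)-1-phenylpentadec-8-en-10-yl acetate | CCCCC[C@H](/C=C\CCCCCCCc1ccccc1)OC(C)=O | intermediate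
7 | bis(pinacolato)diboron | CC1(C)OB(OC1(C)C)B1OC(C)(C)C(C)(C)O1 | starting material
8 | (8Z,10R)-1-[3-(4,4,5,5-tetramethyl-1,3,2-dioxaborolan-2-yl)phenyl]pentadec-8-en-10-yl acetate | CCCCC[C@H](/C=C\CCCCCCCc1cccc(B2OC(C)(C)C(C)(C)O2)c1)OC(C)=O | intermediate (not isolated)
9 | (8Z,10R)-1-[3,5-bis(4,4,5,5-tetramethyl-1,3,2-dioxaborolan-2-yl)phenyl]pentadec-8-en-10-yl acetate | CCCCC[C@H](/C=C\CCCCCCCc1cc(B2OC(C)(C)C(C)(C)O2)cc(B2OC(C)(C)C(C)(C)O2)c1)OC(C)=O | intermediate (not isolated)
10 | (8Z,10R)-1-{3,5-bis[(4,4,5,5-tetramethyl-1,3,2-dioxaborolan-2-yl)oxy]phenyl}pentadec-8-en-10-yl acetate | CCCCC[C@H](/C=C\CCCCCCCc1cc(OB2OC(C)(C)C(C)(C)O2)cc(OB2OC(C)(C)C(C)(C)O2)c1)OC(C)=O | intermediate (not isolated)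
11 | (8Z,10R)-1-(3,5-dihydroxyphenyl)pentadec-8-en-10-yl acetate | CCCCC[C@H](/C=C\CCCCCCCc1cc(O)cc(O)c1)OC(C)=O | target

**Total step count:** 4
**Longest linear sequence:** 4 steps (1 → 4 → 5 → 6 → 11)

**Steps most likely to fail**

Step 4 (Proposed new method). The iridium boryl and hydride species may add to or isomerise the C8=C9 alkene, or the second borylation may stall. On top of this, a statistical share of material is unavoidably diverted into para-monoborylation. The fallback uses known chemistry only and carries both oxygens through as silyl ethers. It sets out from 1 and returns to the route at 11.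
- 5-Bromobenzene-1,3-diol is silylated (TIPSCl, imidazole, DMF) to 1-bromo-3,5-bis(triisopropylsilyloxy)benzene F1.
- Magnesium insertion in THF gives [3,5-bis(triisopropylsilyloxy)phenyl]magnesium bromide F2.
- F2 is coupled with excess 1,7-dibromoheptane under Li2CuCl4 catalysis (Kochi-type coupling) to give 1-(7-bromoheptyl)-3,5-bis(triisopropylsilyloxy)benzene F3.
- The dianion 3, made from 1 as in step 1, is alkylated with F3 to give (10R)-1-[3,5-bis(triisopropylsilyloxy)phenyl]pentadec-8-yn-10-ol F4.
- Lindlar semi-hydrogenation gives (8Z,10R)-1-[3,5-bis(triisopropylsilyloxy)phenyl]pentadec-8-en-10-ol F5.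
- Acetylation (Ac2O, pyridine, DMAP) gives (8Z,10R)-1-[3,5-bis(triisopropylsilyloxy)phenyl]pentadec-8-en-10-yl acetate F6.
- TBAF buffered with AcOH in THF at 0 °C removes both aryl silyl ethers without touching the allylic acetate and delivers 11.

Step 1. The alkylation may be sluggish, the alkoxide oxygen may compete with the acetylide carbon for the bromide, or the strongly basic dianion may eliminate HBr from 2. The fallback masks the hydroxyl so that only carbon can react. It sets out from 1 and returns at 4.
- 1 is silylated (TBSCl, imidazole, DMF) to (R)-tert-butyldimethyl(oct-1-yn-3-yloxy)silane F7.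
- n-BuLi (1 equiv) in THF at −78 °C gives the lithium acetylide of the silyl ether F8.
- F8 is alkylated with 2 in THF/DMPU to give (10R)-tert-butyldimethyl[(1-phenylpentadec-8-yn-10-yl)oxy]silane F9.
- TBAF in THF removes the silyl group and gives 4.

Step 2. The hydrogenation may run on to the saturated chain or isomerise the Z-alkene to E on the palladium surface, giving mixtures that are hard to separate. The fallback replaces catalytic hydrogenation by a dissolving-metal cis-reduction. Alkynol 4 is treated with activated zinc (zinc dust activated with 1,2-dibromoethane and CuBr/LiBr) in refluxing ethanol. This reduces hydroxyl-activated alkynes by electron transfer and protonation to the cis-alkene and cannot reduce an isolated alkene further. It sets out from 4 and returns at 5, with no new isolated compound.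

**Further compounds**
F1 | step 4 | 1-bromo-3,5-bis(triisopropylsilyloxy)benzene | Brc1cc(O[Si](C(C)C)(C(C)C)C(C)C)cc(O[Si](C(C)C)(C(C)C)C(C)C)c1
F2 | step 4 | [3,5-bis(triisopropylsilyloxy)phenyl]magnesium bromide | Br[Mg]c1cc(O[Si](C(C)C)(C(C)C)C(C)C)cc(O[Si](C(C)C)(C(C)C)C(C)C)c1
F3 | step 4 | 1-(7-bromoheptyl)-3,5-bis(triisopropylsilyloxy)benzene | BrCCCCCCCc1cc(O[Si](C(C)C)(C(C)C)C(C)C)cc(O[Si](C(C)C)(C(C)C)C(C)C)c1
F4 | step 4 | (10R)-1-[3,5-bis(triisopropylsilyloxy)phenyl]pentadec-8-yn-10-ol | CCCCC[C@H](C#CCCCCCCCc1cc(O[Si](C(C)C)(C(C)C)C(C)C)cc(O[Si](C(C)C)(C(C)C)C(C)C)c1)O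
F5 | step 4 | (8Z,10R)-1-[3,5-bis(triisopropylsilyloxy)phenyl]pentadec-8-en-10-ol | CCCCC[C@H](/C=C\CCCCCCCc1cc(O[Si](C(C)C)(C(C)C)C(C)C)cc(O[Si](C(C)C)(C(C)C)C(C)C)c1)O
F6 | step 4 | (8Z,10R)-1-[3,5-bis(triisopropylsilyloxy)phenyl]pentadec-8-en-10-yl acetate | CCCCC[C@H](/C=C\CCCCCCCc1cc(O[Si](C(C)C)(C(C)C)C(C)C)cc(O[Si](C(C)C)(C(C)C)C(C)C)c1)OC(C)=O
F7 | step 1 | (R)-tert-butyldimethyl(oct-1-yn-3-yloxy)silane | CCCCC[C@H](C#C)O[Si](C)(C)C(C)(C)C
F8 | step 1 | lithium acetylide of F7 (R) | CCCCC[C@H](C#[C-])O[Si](C)(C)C(C)(C)C.[Li+]
F9 | step 1 | (10R)-tert-butyldimethyl[(1-phenylpentadec-8-yn-10-yl)oxy]silane | CCCCC[C@H](C#CCCCCCCCc1ccccc1)O[Si](C)(C)C(C)(C)C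
F0 | step 2 | none | none
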